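**Plan**

1. Numbering of the target: C1 lactone C=O, C2 ring CH2, C3 ring CH–O(peroxide), C4 C(Me)–O(lactone), C5 CH2, C6 C(Me)–OO, C8 CHMe, C12=C13 alkene, C14 benzylic CH2.
2. Enabling feature: C2 sits between the lactone carbonyl C1 and C3; C3 carries the peroxide oxygen and C4 the lactone oxygen. A vinyl group (C2=C3) on the tertiary carbinol C4, with a hydroperoxide on C6, can therefore take the peroxide oxygen at C3, CO at C2 and the C4 oxygen at the acyl carbon in one palladium cycle.
3. Retrosynthesis: cut C1–C2, C1–O and C3–O (both rings open to the acyclic hydroperoxy allylic alcohol 19, C1 leaves as CO). Then cut C6–OO (alkene peroxidation), C2=C3 and C6=CH2 (methylenations), C4–C5 (pyruvate aldol), C8–Me (conjugate addition), C7=C8 (Wittig), C12–Me and C13–C14 (carboalumination–benzylation).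
4. Forward: side chain (steps 1–4), C3–C6 unit (steps 5–9), peroxide (steps 10–11), then the 1,2-dioxane (C3–O) and the γ-lactone (C1–C2, C1–O) in the same step 12.
5. Stereochemistry: 12E from syn-carbometalation; C8 (S) from catalytic asymmetric conjugate addition; C4 (R) from a copper bis(oxazoline) pyruvate aldol; C6 (R) from a radical peroxidation without facial control, followed by separation of the epimers; C3 (R) from C4 in the cyclisation (cis ring fusion).

Key step: step 12

Remark: step 10 cannot control the configuration at C6, so it is assumed that the two C6 epimers of 18 can be separated by chromatography (otherwise the epimeric bicycles are separated after step 12). The senses of induction in steps 4 and 6 follow the accepted catalyst models and are to be confirmed by correlation.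

**Route**

Step 1
Reactants: 1 hex-5-yn-1-ol; 2 benzyl bromide
Product: 4 (E)-5-methyl-7-phenylhept-5-en-1-ol, via alkenylalane 3 (not isolated)
Conditions: Me3Al (3 equiv), Cp2ZrCl2 (0.25 equiv), CH2Cl2, 0 to 23 °C; then 2, Pd(PPh3)4 (5 mol%), THF, 23 °C; aq. HCl
Reagents that add atoms: trimethylaluminium, C[Al](C)C; benzyl bromide (2), BrCc1ccccc1
Why: Negishi zirconium-catalysed carboalumination adds methyl and aluminium syn across the terminal alkyne with methyl on the internal carbon, and the alkenylalane 3 is benzylated with retention by zerovalent palladium cross-coupling, which fixes the (E)-trisubstituted alkene (methyl cis to benzyl).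

Step 2
Reactants: 4 (E)-5-methyl-7-phenylhept-5-en-1-ol
Product: 5 (E)-5-methyl-7-phenylhept-5-enal
Conditions: TEMPO (10 mol%), PhI(OAc)2 (1.1 equiv), CH2Cl2, 23 °C
Reagents that add atoms: none
Why: Nitroxyl-catalysed alcohol oxidation stops at the aldehyde and leaves the trisubstituted alkene untouched.

Step 3
Reactants: 5 (E)-5-methyl-7-phenylhept-5-enal; 6 1-(triphenylphosphoranylidene)propan-2-one
Product: 7 (3E,8E)-8-methyl-10-phenyldeca-3,8-dien-2-one
Conditions: 6 (1.2 equiv), toluene, 80 °C
Reagents that add atoms: 1-(triphenylphosphoranylidene)propan-2-one (6), CC(=O)C=P(c1ccccc1)(c1ccccc1)c1ccccc1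
Why: Wittig olefination with a stabilised acyl ylide should give the (E)-enone.

Step 4
Reactants: 7 (3E,8E)-8-methyl-10-phenyldeca-3,8-dien-2-one
Product: 9 (4S,8E)-4,8-dimethyl-10-phenyldec-8-en-2-one, via magnesium enolate 8 (not isolated)
Conditions: MeMgBr (1.2 equiv), CuBr·SMe2 (5 mol%), Josiphos ligand (S)-1-[(R)-2-(diphenylphosphino)ferrocenyl]ethyldicyclohexylphosphine (6 mol%; its mirror image if the sense of induction requires it), t-BuOMe, −75 °C; aq. NH4Cl
Reagents that add atoms: methylmagnesium bromide, C[Mg]Br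
Why: Copper-catalysed asymmetric conjugate addition of a Grignard reagent to a linear (E)-enone sets the C8 methyl stereocentre (S) by catalyst control, and the remote trisubstituted alkene is inert.

Step 5
Reactants: 9 (4S,8E)-4,8-dimethyl-10-phenyldec-8-en-2-one
Product: 11 trimethyl{[(4S,8E)-4,8-dimethyl-10-phenyldeca-1,8-dien-2-yl]oxy}silane, via lithium enolate 10 (not isolated)
Conditions: LiN(i-Pr)2 (1.1 equiv), THF, −78 °C; then Me3SiCl, −78 to 0 °C; pentane, filtration
Reagents that add atoms: chlorotrimethylsilane, C[Si](C)(C)Cl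
Why: Kinetic deprotonation of the methyl ketone by a hindered amide base removes a methyl proton (the β-branched methylene side is more hindered), and O-silylation gives the less substituted silyl enol ether.

Step 6
Reactants: 11 trimethyl{[(4S,8E)-4,8-dimethyl-10-phenyldeca-1,8-dien-2-yl]oxy}silane; 12 methyl pyruvate
Product: 13 methyl (2R,6S,10E)-2,6,10-trimethyl-4-oxo-12-phenyl-2-(trimethylsilyloxy)dodec-10-enoate
Conditions: [Cu((R,R)-t-Bu-box)](OTf)2 (10 mol%), 12 (1.2 equiv), THF, −78 °C; non-acidic work-up, Et3N-treated silica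
Reagents that add atoms: methyl pyruvate (12), CC(=O)C(=O)OC
Why: Mukaiyama aldol addition to pyruvate bound in a bidentate fashion to the copper bis(oxazoline) Lewis acid, in which the (R,R)-ligand shields the si face of the ketone so that attack on the re face sets the tertiary carbinol C4 (R), and silyl transfer delivers the product as its silyl ether, which blocks retro-aldol cleavage.

Step 7
Reactants: 13 methyl (2R,6S,10E)-2,6,10-trimethyl-4-oxo-12-phenyl-2-(trimethylsilyloxy)dodec-10-enoate
Product: 14 methyl (2R,6S,10E)-2,6,10-trimethyl-4-methylidene-12-phenyl-2-(trimethylsilyloxy)dodec-10-enoate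
Conditions: Ph3PCH3Br, KN(SiMe3)2, THF, −78 to 0 °C
Reagents that add atoms: methylenetriphenylphosphorane (from methyltriphenylphosphonium bromide), C=P(c1ccccc1)(c1ccccc1)c1ccccc1
Why: Wittig methylenation is chemoselective for the ketone over the hindered ester and installs the 1,1-disubstituted alkene whose CH2 later becomes the C6 methyl group.

Step 8
Reactants: 14 methyl (2R,6S,10E)-2,6,10-trimethyl-4-methylidene-12-phenyl-2-(trimethylsilyloxy)dodec-10-enoate
Product: 16 (2R,6S,10E)-2,6,10-trimethyl-4-methylidene-12-phenyl-2-(trimethylsilyloxy)dodec-10-enal, via aluminium hemiacetal 15 (not isolated)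
Conditions: i-Bu2AlH (1.1 equiv), CH2Cl2, −78 °C; MeOH, then aq. KNaC4H4O6
Reagents that add atoms: none
Why: Partial hydride reduction of an α-silyloxy ester stops at the aldehyde because the aluminium hemiacetal 15 persists at −78 °C until work-up, and the quaternary α-carbon cannot epimerise.

Step 9
Reactants: 16 (2R,6S,10E)-2,6,10-trimethyl-4-methylidene-12-phenyl-2-(trimethylsilyloxy)dodec-10-enal
Product: 17 trimethyl{[(3R,7S,11E)-3,7,11-trimethyl-5-methylidene-13-phenyltrideca-1,11-dien-3-yl]oxy}silane
Conditions: Ph3PCH3Br, KN(SiMe3)2, THF, −78 to 0 °C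
Reagents that add atoms: methylenetriphenylphosphorane (from methyltriphenylphosphonium bromide), C=P(c1ccccc1)(c1ccccc1)c1ccccc1
Why: Wittig methylenation of the non-enolisable aldehyde gives the vinyl group (C2=C3) of the tertiary allylic silyl ether.

Step 10
Reactants: 17 trimethyl{[(3R,7S,11E)-3,7,11-trimethyl-5-methylidene-13-phenyltrideca-1,11-dien-3-yl]oxy}silane
Product: 18 triethyl{[(3R,5R,7S,11E)-3,5,7,11-tetramethyl-13-phenyl-3-(trimethylsilyloxy)trideca-1,11-dien-5-yl]peroxy}silane
Conditions: Co(thd)2 (thd = 2,2,6,6-tetramethylheptane-3,5-dionate, 10 mol%), O2 (1 atm), Et3SiH (2 equiv), 1,2-dichloroethane, 23 °C; preparative HPLC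
Reagents that add atoms: dioxygen, O=O; triethylsilane, CC[SiH](CC)CC
Why: Mukaiyama–Isayama hydroperoxysilylation, in which hydrogen-atom transfer from a cobalt hydride to the CH2 end of the 1,1-disubstituted alkene (expected to be faster than to the hindered vinyl group or the trisubstituted alkene) gives a tertiary radical that traps O2 on both faces, so the (5R)-epimer should form together with its (5S)-epimer and is isolated by chromatography.

Step 11
Reactants: 18 triethyl{[(3R,5R,7S,11E)-3,5,7,11-tetramethyl-13-phenyl-3-(trimethylsilyloxy)trideca-1,11-dien-5-yl]peroxy}silane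
Product: 19 (3R,5R,7S,11E)-5-hydroperoxy-3,5,7,11-tetramethyl-13-phenyltrideca-1,11-dien-3-ol
Conditions: n-Bu4NF (2.2 equiv), AcOH (2.2 equiv), THF, 0 °C
Reagents that add atoms: none
Why: Buffered fluoride desilylation cleaves both Si–O bonds (silyl peroxide and tertiary silyl ether) without ionising the tertiary allylic alcohol or reducing the O–O bond.

Step 12
Reactants: 19 (3R,5R,7S,11E)-5-hydroperoxy-3,5,7,11-tetramethyl-13-phenyltrideca-1,11-dien-3-ol
Product: 22 plakortolide G, via alkylpalladium acetate 20 (not isolated), via acylpalladium acetate 21 (not isolated)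
Conditions: Pd(OAc)2 (10 mol%), 1,4-benzoquinone (2 equiv), CO (1 atm), 1,2-dichloroethane, 23 °C
Reagents that add atoms: carbon monoxide, [C-]#[O+]
Why: Proposed new method: divalent palladium, held by the C4 hydroxyl, activates the vinyl group, and the terminal oxygen of the C6 hydroperoxide attacks the internal alkene carbon C3 anti to the metal (6-exo-trig, closing the 1,2-dioxane) to give alkylpalladium 20; CO insertion then forms the C2–C1 bond (acylpalladium 21), the C4 hydroxyl captures the acyl group (5-exo-trig, closing the γ-lactone), and benzoquinone returns zerovalent palladium to the divalent state. The closest known reactions are the palladium-mediated hydroxycyclisation–carbonylation–lactonisation of ene-diols to bicyclic furano- and pyranolactones and the palladium-catalysed Wacker-type cyclisation of unsaturated tertiary hydroperoxides to 1,2-dioxanes; what is new is trapping the peroxypalladation intermediate with CO. The new stereocentre C3 is set by C4: the five-membered Pd–C2–C3–C4–O chelate holds C2 and the C4 oxygen synclinal on one face of the forming dioxane, so the cis-fused bicycle (H at C3 cis to the C4 methyl) is expected, and the reversibility of peroxypalladation should return any mismatched adduct to 19. The step needs chemoselectivity for CO insertion over β-hydride elimination and over O–O cleavage in 20, whose only β-hydrogen is on the peroxide carbon, which 1 atm of CO should secure; no copper salt is used, to avoid one-electron decomposition of the hydroperoxide. It also needs site selectivity for the vinyl group over the remote trisubstituted alkene, which the hydroxyl chelation and the six-membered transition state should provide.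

**Compound list**

1 | hex-5-yn-1-ol | C#CCCCCO | starting material
2 | benzyl bromide | BrCc1ccccc1 | starting material
3 | (E)-alkenyldimethylalane of 1 (aluminium alkoxide), formed in the flask | C[Al](C)OCCCC/C(C)=C/[Al](C)C | intermediate
4 | (E)-5-methyl-7-phenylhept-5-en-1-ol | OCCCC/C(C)=C/Cc1ccccc1 | intermediate
5 | (E)-5-methyl-7-phenylhept-5-enal | O=CCCC/C(C)=C/Cc1ccccc1 | intermediate
6 | 1-(triphenylphosphoranylidene)propan-2-one | CC(=O)C=P(c1ccccc1)(c1ccccc1)c1ccccc1 | starting material
7 | (3E,8E)-8-methyl-10-phenyldeca-3,8-dien-2-one | CC(=O)/C=C/CCC/C(C)=C/Cc1ccccc1 | intermediate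
8 | bromomagnesium enolate of 9, formed in the flask | CC(O[Mg]Br)=C[C@@H](C)CCC/C(C)=C/Cc1ccccc1 | intermediate
9 | (4S,8E)-4,8-dimethyl-10-phenyldec-8-en-2-one | CC(=O)C[C@@H](C)CCC/C(C)=C/Cc1ccccc1 | intermediate
10 | lithium enolate of 9 (methyl side), formed in the flask | C=C(O[Li])C[C@@H](C)CCC/C(C)=C/Cc1ccccc1 | intermediate
11 | trimethyl{[(4S,8E)-4,8-dimethyl-10-phenyldeca-1,8-dien-2-yl]oxy}silane | C=C(O[Si](C)(C)C)C[C@@H](C)CCC/C(C)=C/Cc1ccccc1 | intermediate
12 | methyl pyruvate | CC(=O)C(=O)OC | starting material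
13 | methyl (2R,6S,10E)-2,6,10-trimethyl-4-oxo-12-phenyl-2-(trimethylsilyloxy)dodec-10-enoate | COC(=O)[C@](C)(O[Si](C)(C)C)CC(=O)C[C@@H](C)CCC/C(C)=C/Cc1ccccc1 | intermediate
14 | methyl (2R,6S,10E)-2,6,10-trimethyl-4-methylidene-12-phenyl-2-(trimethylsilyloxy)dodec-10-enoate | COC(=O)[C@](C)(O[Si](C)(C)C)CC(=C)C[C@@H](C)CCC/C(C)=C/Cc1ccccc1 | intermediate
15 | diisobutylaluminium hemiacetal of 14, formed in the flask | COC(O[Al](CC(C)C)CC(C)C)[C@](C)(O[Si](C)(C)C)CC(=C)C[C@@H](C)CCC/C(C)=C/Cc1ccccc1 | intermediate
16 | (2R,6S,10E)-2,6,10-trimethyl-4-methylidene-12-phenyl-2-(trimethylsilyloxy)dodec-10-enal | O=C[C@](C)(O[Si](C)(C)C)CC(=C)C[C@@H](C)CCC/C(C)=C/Cc1ccccc1 | intermediate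
17 | trimethyl{[(3R,7S,11E)-3,7,11-trimethyl-5-methylidene-13-phenyltrideca-1,11-dien-3-yl]oxy}silane | C=C[C@](C)(O[Si](C)(C)C)CC(=C)C[C@@H](C)CCC/C(C)=C/Cc1ccccc1 | intermediate
18 | triethyl{[(3R,5R,7S,11E)-3,5,7,11-tetramethyl-13-phenyl-3-(trimethylsilyloxy)trideca-1,11-dien-5-yl]peroxy}silane | C=C[C@](C)(O[Si](C)(C)C)C[C@](C)(OO[Si](CC)(CC)CC)C[C@@H](C)CCC/C(C)=C/Cc1ccccc1 | intermediate
19 | (3R,5R,7S,11E)-5-hydroperoxy-3,5,7,11-tetramethyl-13-phenyltrideca-1,11-dien-3-ol | C/C(=C\Cc1ccccc1)CCC[C@H](C)C[C@@](C)(OO)C[C@@](C)(O)C=C | intermediate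
20 | alkylpalladium acetate: 1,2-dioxane closed, Pd on C2, C4 hydroxyl free, formed in the flask | C/C(=C\Cc1ccccc1)CCC[C@H](C)C[C@]1(C)C[C@@](C)(O)[C@@H](C[Pd]OC(C)=O)OO1 | intermediate
21 | acylpalladium acetate: CO inserted into the C2–Pd bond of 20, formed in the flask | C/C(=C\Cc1ccccc1)CCC[C@H](C)C[C@]1(C)C[C@@](C)(O)[C@@H](CC(=O)[Pd]OC(C)=O)OO1 | intermediate
22 | plakortolide G: cis-fused 1,2-dioxane/γ-lactone, (3R,4R,6R) in the numbering above, with the (2S,6E)-2,6-dimethyl-8-phenyloct-6-en-1-yl chain on C6 | C/C(=C\Cc1ccccc1)CCC[C@H](C)C[C@]1(C)C[C@@]2(C)OC(=O)C[C@H]2OO1 | target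

**Step count and risks**

Total step count: 12. Longest linear sequence: 12 steps (from 1).

Steps most likely to fail:

1. Step 12 (proposed new method). The peroxypalladation intermediate may lose a β-hydride or undergo O–O cleavage faster than it inserts CO, and zerovalent palladium may reduce the hydroperoxide. The fallback uses known chemistry and sets out from 17. The silyl ether is cleaved (K2CO3, MeOH) to (3R,7S,11E)-3,7,11-trimethyl-5-methylidene-13-phenyltrideca-1,11-dien-3-ol F1. This is acylated (acryloyl chloride, i-Pr2NEt, DMAP) to the corresponding prop-2-enoate F2. Ring-closing metathesis (second-generation Grubbs catalyst, (H2IMes)(PCy3)Cl2Ru=CHPh, CH2Cl2, 40 °C) gives (5R)-5-methyl-5-[(4S,8E)-4,8-dimethyl-2-methylidene-10-phenyldec-8-en-1-yl]furan-2(5H)-one F3. Cobalt-mediated hydroperoxysilylation under the conditions of step 10 gives the butenolide triethylsilyl peroxide F4 (with its C6 epimer, to be separated). Desilylation (n-Bu4NF, AcOH) gives the butenolide hydroperoxide F5, and an amine base (Et2NH, CF3CH2OH) should induce 6-exo conjugate addition of the hydroperoxide to the butenolide; the tether on the γ-carbon allows only the cis-fused bicycle. The fallback comes back to the route at 22.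

2. Step 10. Hydrogen-atom transfer to the trisubstituted side-chain alkene, or cyclisation of the tertiary peroxyl radical onto the vinyl group, may compete with the wanted peroxidation; facial control at C6 is absent in any case. The fallback sets out from 17 and replaces the radical step by an ionic Markovnikov addition. Hydroperoxymercuration (Hg(OAc)2, ethereal H2O2, CH2Cl2, 0 °C) should favour the 1,1-disubstituted alkene and give the β-(acetoxymercurio) tertiary hydroperoxide F6. Alkaline NaBH4 demercuration gives (3R,5R,7S,11E)-5-hydroperoxy-3,5,7,11-tetramethyl-13-phenyl-3-(trimethylsilyloxy)trideca-1,11-diene F7 (C5 epimers again to be separated). Fluoride desilylation (n-Bu4NF, AcOH) comes back to the route at 19.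

3. Step 7. The basic ylide may cause β-elimination of silanolate or retro-aldol cleavage of the β-silyloxy ketone before olefination. The fallback sets out from 9 and avoids olefinating an aldol product. Wittig methylenation of 9 (Ph3PCH3Br, KN(SiMe3)2) gives (4S,8E)-2,4,8-trimethyl-10-phenyldeca-1,8-diene F8. A copper bis(oxazoline)-catalysed carbonyl-ene reaction with 12 ([Cu((R,R)-t-Bu-box)](SbF6)2, CH2Cl2, 23 °C), with transfer of a methyl hydrogen, gives methyl (2R,6S,10E)-2-hydroxy-2,6,10-trimethyl-4-methylidene-12-phenyldodec-10-enoate F9. Silylation (Me3SiCl, imidazole) comes back to the route at 14.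

**Further compounds**

F1 | step 12 | (3R,7S,11E)-3,7,11-trimethyl-5-methylidene-13-phenyltrideca-1,11-dien-3-ol | C=C[C@](C)(O)CC(=C)C[C@@H](C)CCC/C(C)=C/Cc1ccccc1
F2 | step 12 | (3R,7S,11E)-3,7,11-trimethyl-5-methylidene-13-phenyltrideca-1,11-dien-3-yl prop-2-enoate | C=CC(=O)O[C@@](C)(C=C)CC(=C)C[C@@H](C)CCC/C(C)=C/Cc1ccccc1
F3 | step 12 | (5R)-5-methyl-5-[(4S,8E)-4,8-dimethyl-2-methylidene-10-phenyldec-8-en-1-yl]furan-2(5H)-one | O=C1C=C[C@@](C)(CC(=C)C[C@@H](C)CCC/C(C)=C/Cc1ccccc1)O1
F4 | step 12 | (5R)-5-methyl-5-[(2R,4S,8E)-2,4,8-trimethyl-10-phenyl-2-(triethylsilylperoxy)dec-8-en-1-yl]furan-2(5H)-one | O=C1C=C[C@@](C)(C[C@](C)(OO[Si](CC)(CC)CC)C[C@@H](C)CCC/C(C)=C/Cc1ccccc1)O1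
F5 | step 12 | (5R)-5-[(2R,4S,8E)-2-hydroperoxy-2,4,8-trimethyl-10-phenyldec-8-en-1-yl]-5-methylfuran-2(5H)-one | O=C1C=C[C@@](C)(C[C@](C)(OO)C[C@@H](C)CCC/C(C)=C/Cc1ccccc1)O1
F6 | step 10 | (3R,7S,11E)-5-[(acetoxymercurio)methyl]-5-hydroperoxy-3,7,11-trimethyl-13-phenyl-3-(trimethylsilyloxy)trideca-1,11-diene (C5 epimer that leads to 19) | C=C[C@](C)(O[Si](C)(C)C)C[C@](C[Hg]OC(C)=O)(OO)C[C@@H](C)CCC/C(C)=C/Cc1ccccc1
F7 | step 10 | (3R,5R,7S,11E)-5-hydroperoxy-3,5,7,11-tetramethyl-13-phenyl-3-(trimethylsilyloxy)trideca-1,11-diene | C=C[C@](C)(O[Si](C)(C)C)C[C@](C)(OO)C[C@@H](C)CCC/C(C)=C/Cc1ccccc1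
F8 | step 7 | (4S,8E)-2,4,8-trimethyl-10-phenyldeca-1,8-diene | C=C(C)C[C@@H](C)CCC/C(C)=C/Cc1ccccc1
F9 | step 7 | methyl (2R,6S,10E)-2-hydroxy-2,6,10-trimethyl-4-methylidene-12-phenyldodec-10-enoate | COC(=O)[C@](C)(O)CC(=C)C[C@@H](C)CCC/C(C)=C/Cc1ccccc1
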